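Two constants carry this flask, and the red run gives both if each curve is replaced by its mean over a window. I called a the share of starting material made into target per minute, and k the share of target lost per minute. The loss is my assumption, and so is holding a steady, although the reagent, at 1.00 M against 0.400 M, falls as it is used.

| flask | starting material | reagent | time |
|---|---|---|---|
| red | 0.400 M | 1.00 M |  |
| ochre | 0.200 M | 0.800 M |  |
| blue | 0.400 M | 2.00 M |  |
| grey | 0.800 M | 1.00 M |  |
| amber | 0.400 M | 1.00 M | 110 min |

| red run: time / min | red run: [target] / M | ochre run: time / min | ochre run: [target] / M | blue run: time / min | blue run: [target] / M | grey run: time / min | grey run: [target] / M |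
|---|---|---|---|---|---|---|---|
| 1.7 | 0.012 | 1.7 | 0 | 1.7 | 0.023 | 1.7 | 0.018 |
| 5.1 | 0.024 | 5.1 | 0.023 | 5.1 | 0.052 | 5.1 | 0.042 |
| 9.8 | 0.045 | 9.8 | 0.023 | 9.8 | 0.080 | 9.8 | 0.077 |
| 16 | 0.060 | 16 | 0.034 | 16 | 0.118 | 16 | 0.096 |
| 22 | 0.075 | 22 | 0.041 | 22 | 0.137 | 22 | 0.121 |
| 30 | 0.087 | 30 | 0.045 | 30 | 0.158 | 30 | 0.143 |
| 38 | 0.094 | 38 | 0.053 | 38 | 0.162 | 38 | 0.148 |

(scatter of a reading: 0.004 M)

- Overall: starting material + reagent -> target.
- Constant volume, constant temperature.
- What is held in complexes is read along with the free species.
- An order is taken over about fifteen percent of the charge, up and down.

- the power of [reagent] that the first rate follows, about the charge of the red run; measure it at two percent of starting material made into target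
- the power of [starting material] that the first rate follows, about the charge of the red run; measure it at two percent of starting material made into target (one fixed amount of target, the same in the runs compared)
- target in the amber run at 110 min, as a share of the starting material charged

The red run reached 11.2% of the charge by 9.8 min, which gave a rough value:

rough a = 0.0115 /min

Between 22 min and 38 min the share gained 0.00297 /min, less than the 0.00814 /min that making should still have supplied at 30 min. I booked that gap as loss, against the mean share 21.7%:

rough k = 0.0238 /min

I then put this loss back into the first window and read the late window again:

a = 0.0136 /min, k = 0.0279 /min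

Folded together, these give D = a/k = 0.487, the making-to-loss number: the target stops rising where its share equals D times the share of starting material remaining. For the red charge, which the amber run repeats, I reckoned that top at 50.4 min and 24.6%, and after it the target falls, so a flattening curve is not an end point. D gives the height but not the clock, so I also needed k·t = 3.07:

share at 110 min = D/(1 − D) × (exp(−a·t) − exp(−k·t)) = 16.9%

This figure is an estimate, since the same a turns 77.6% of the starting material of the amber run by 110 min, which takes 31.0% of its reagent, and I had held a steady.

As a test, the same curve gives 15.6% at 16 min, a reading I had not used, which stood at 15.0%, a gap smaller than the scatter of 1.00% of the charge.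

The forecast gave 0.95 in reagent, 0.67 in starting material and 27.5%, above my figure, for runs that “level off well short of completion”.

The amber run gave 17.4%, which is 0.707 of the top reckoned from D, with orders 1.1 in reagent and 0.69 in starting material.

    starting material ⇌ intermediate, settled at all times (0.04240)
    intermediate + reagent → target (0.7620 /M/min)
    target → decomposed product (0.02772 /min)
    2 starting material ⇌ idle substrate dimer, settled at all times (3.450 /M)

The target goes on to decomposed product. The grey run, with 0.800 M of starting material against 0.400 M, made target early at 1.6 times the red rate, which lowers D to 0.384. The curve then gives 19.9% of the grey charge at 38 min, where the reading stood at 18.5%.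

(The readings are simulated on assumed constants.)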